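A direct plan would couple two commercial benzaldehydes by copper-catalysed O-arylation to the diaryl ether dialdehyde A1, add an ω-alkenyl Grignard reagent twice to reach the diene diol A2, close the ring by metathesis to the macrocyclic alkene diol A3, and finish by hydrogenation/hydrogenolysis to the trimethyl ether A4 and demethylation. Its weakest steps would be:
- the O-arylation, because the phenol is flanked by two methoxy groups and deactivated by a para-formyl group;
- the macrocyclising metathesis, because an unbiased 22-membered ring would form only at millimolar dilution against oligomerisation;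
- the removal of the two benzylic hydroxyl groups, because they would be made only to be cleaved, and the one on the meta-oxygenated ring is not activated for hydrogenolysis.

The new route disconnects ring A itself. With ring A numbered C1 (OH), C3 (OAr), C5 (alkyl), the bonds C1–C2 and C3–C4 are cut, which leads back to an open-chain precursor in which an ethynyl ether on the oxygen of ring B is tethered by the C14 chain to a 3-alkylcyclobutenone. One thermal vinylketene/ynol ether benzannulation would build ring A around the ether oxygen, set its 1,3,5-pattern with the free C1 hydroxyl, and close the 22-membered ring. No aryl C–O bond is made by coupling, no metathesis is needed, and the chain arrives fully saturated, so no carbinol is made and removed.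

Key step: step 5

Assumption: the target contains no stereocentre and no stereogenic double bond, so the structure as drawn is its only stereoisomer and nothing has to be controlled.

Step 1
Reactants: 1 4-bromo-2,6-dimethoxyphenol; 2 trichloroethylene
Product: 3 5-bromo-2-{[(E)-1,2-dichloroethenyl]oxy}-1,3-dimethoxybenzene
Conditions: K2CO3 (2 equiv), DMF, 70 °C
Reagents that add atoms: none
Why: Base-mediated dichlorovinylation of a phenol, in which K2CO3 turns trichloroethylene into dichloroacetylene in situ and the phenoxide adds anti across it to give the (E)-1,2-dichlorovinyl ether (a masked ethynyl ether); the small linear electrophile is not hindered by the two ortho methoxy groups and the aryl bromide is inert.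

Step 2
Reactants: 3 5-bromo-2-{[(E)-1,2-dichloroethenyl]oxy}-1,3-dimethoxybenzene; 4 1,14-dibromotetradecane (3 equiv)
Product: 6 5-(14-bromotetradecyl)-2-{[(E)-1,2-dichloroethenyl]oxy}-1,3-dimethoxybenzene, via arylmagnesium bromide 5 (not isolated)
Conditions: Mg, LiCl, THF, 0 °C → rt; then 4, Li2CuCl4 (5 mol %), NMP, THF, 0 °C → rt
Reagents that add atoms: none
Why: LiCl-assisted magnesium insertion into the aryl C–Br bond followed by a Kochi-type copper-catalysed sp2–sp3 coupling with a primary bromide; the excess of the α,ω-dibromide should keep the coupling at one end, and the vinylic C–Cl bonds should neither insert magnesium nor couple under these mild conditions.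

Step 3
Reactants: 6 5-(14-bromotetradecyl)-2-{[(E)-1,2-dichloroethenyl]oxy}-1,3-dimethoxybenzene; 7 3-ethoxycyclobut-2-en-1-one
Product: 9 (±)-1-(14-{4-[(E)-1,2-dichloroethenyl]oxy-3,5-dimethoxyphenyl}tetradecyl)-3-ethoxycyclobut-2-en-1-ol, via alkylmagnesium bromide 8 (not isolated)
Conditions: Mg, THF, rt → 35 °C; then 7 (1.2 equiv), THF, −78 °C; sat. aq. NaHCO3; used crude
Reagents that add atoms: none
Why: Grignard formation at the primary bromide and 1,2-addition to the carbonyl of the vinylogous ester (first half of a Stork–Danheiser sequence) should give the β-ethoxy allylic carbinol, which a cold, weakly basic work-up keeps intact; its racemic stereocentre disappears in step 4.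

Step 4
Reactants: 9 (±)-1-(14-{4-[(E)-1,2-dichloroethenyl]oxy-3,5-dimethoxyphenyl}tetradecyl)-3-ethoxycyclobut-2-en-1-ol
Product: 12 3-{14-[4-(ethynyloxy)-3,5-dimethoxyphenyl]tetradecyl}cyclobut-2-en-1-one, via dilithio alkoxide acetylide 10 (not isolated), via ynol ether carbinol 11 (not isolated)
Conditions: n-BuLi (3.3 equiv), THF, −78 °C; then 0.5 M aq. HCl, −78 → 0 °C, 15 min
Reagents that add atoms: water, O
Why: n-BuLi should convert the dichlorovinyl ether into the lithium aryloxyacetylide (deprotonation, loss of LiCl, Cl/Li exchange on the chloroalkyne) while the carbinol is held as its lithium alkoxide at −78 °C, and dilute acid should then protonate the acetylide and effect the vinylogous hydrolysis (Stork–Danheiser transposition) to the 3-alkylcyclobutenone much faster than it hydrates an aryl ynol ether.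

Step 5
Reactants: 12 3-{14-[4-(ethynyloxy)-3,5-dimethoxyphenyl]tetradecyl}cyclobut-2-en-1-one
Product: 17 ring-B di-O-methyl ether of robustol (22-membered diaryl ether macrocycle with free C1 hydroxyl on ring A and two methoxy groups on ring B), via vinylketene 13 (not isolated), via macrocyclic alkenylcyclobutenone 14 (not isolated), via dienylketene 15 (not isolated), via cyclohexadienone 16 (not isolated)
Conditions: PhMe (degassed), 1 mM, 110 °C, syringe-pump addition of 12 over 12 h, then 12 h, Ar
Reagents that add atoms: none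
Why: Proposed new method: heating should open the 3-alkylcyclobutenone reversibly (4π, conrotatory) to vinylketene 13, whose ketene C=C undergoes a regiospecific [2+2] cycloaddition with the tethered electron-rich aryl ethynyl ether (the nucleophilic terminal alkyne carbon bonds to the ketene carbonyl carbon) to give alkenylcyclobutenone 14, and 4π ring opening to dienylketene 15, 6π electrocyclisation to cyclohexadienone 16 and tautomerisation then deliver the phenol, the net change being insertion of the two alkyne carbons between C1 and C2 of the cyclobutenone. The closest known reaction type is the intermolecular Danheiser benzannulation of 3-alkylcyclobutenones with alkoxy- and siloxyalkynes, which gives 5-alkylresorcinol monoethers but has not been used to close a large ring. The 22-membered ring is closed in the ketene–alkyne [2+2] step (end-to-end cycloaddition through the 14-carbon tether, forming C1–C2 and C3–C4 of ring A), and ring A is closed by the 6π electrocyclisation (C1–C6) and fixed by aromatisation. No stereocentre remains in 17, because the single sp3 centre of 14 is erased on ring opening. The step needs regioselectivity (OAr meta to OH, hydrogen at C2), which the polarisation of the ynol ether and of the ketene secures, and it needs ring closure to beat intermolecular reaction, which high dilution should secure because untrapped vinylketene reverts to the cyclobutenone instead of accumulating, so that ketene dimerisation and acylation of the product phenol stay slow.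

Step 6
Reactants: 17 ring-B di-O-methyl ether of robustol
Product: 18 robustol
Conditions: BBr3 (5 equiv), CH2Cl2, −78 °C → rt; then H2O
Reagents that add atoms: none
Why: Lewis acid-mediated cleavage of the two aryl methyl ethers with BBr3 should leave the diaryl ether and the alkyl bridge untouched, and no stereocentre is involved.

Compound list

1 | 4-bromo-2,6-dimethoxyphenol | COc1cc(Br)cc(OC)c1O | starting material
2 | trichloroethylene | ClC=C(Cl)Cl | starting material
3 | 5-bromo-2-{[(E)-1,2-dichloroethenyl]oxy}-1,3-dimethoxybenzene | COc1cc(Br)cc(OC)c1O/C(Cl)=C\Cl | intermediate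
4 | 1,14-dibromotetradecane | BrCCCCCCCCCCCCCCBr | starting material
5 | {4-[(E)-1,2-dichloroethenyl]oxy-3,5-dimethoxyphenyl}magnesium bromide (not isolated) | COc1cc([Mg]Br)cc(OC)c1O/C(Cl)=C\Cl | intermediate
6 | 5-(14-bromotetradecyl)-2-{[(E)-1,2-dichloroethenyl]oxy}-1,3-dimethoxybenzene | COc1cc(CCCCCCCCCCCCCCBr)cc(OC)c1O/C(Cl)=C\Cl | intermediate
7 | 3-ethoxycyclobut-2-en-1-one | CCOC1=CC(=O)C1 | starting material
8 | (14-{4-[(E)-1,2-dichloroethenyl]oxy-3,5-dimethoxyphenyl}tetradecyl)magnesium bromide (not isolated) | COc1cc(CCCCCCCCCCCCCC[Mg]Br)cc(OC)c1O/C(Cl)=C\Cl | intermediate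
9 | (±)-1-(14-{4-[(E)-1,2-dichloroethenyl]oxy-3,5-dimethoxyphenyl}tetradecyl)-3-ethoxycyclobut-2-en-1-ol (racemic) | COc1cc(CCCCCCCCCCCCCCC2(O)CC(OCC)=C2)cc(OC)c1O/C(Cl)=C\Cl | intermediate
10 | lithium 3-ethoxy-1-(14-{4-[(lithioethynyl)oxy]-3,5-dimethoxyphenyl}tetradecyl)cyclobut-2-en-1-olate (racemic, not isolated) | [Li]C#COc1c(OC)cc(CCCCCCCCCCCCCCC2(O[Li])CC(OCC)=C2)cc1OC | intermediate
11 | (±)-3-ethoxy-1-{14-[4-(ethynyloxy)-3,5-dimethoxyphenyl]tetradecyl}cyclobut-2-en-1-ol (racemic, not isolated) | C#COc1c(OC)cc(CCCCCCCCCCCCCCC2(O)CC(OCC)=C2)cc1OC | intermediate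
12 | 3-{14-[4-(ethynyloxy)-3,5-dimethoxyphenyl]tetradecyl}cyclobut-2-en-1-one | C#COc1c(OC)cc(CCCCCCCCCCCCCCC2=CC(=O)C2)cc1OC | intermediate
13 | 3-{14-[4-(ethynyloxy)-3,5-dimethoxyphenyl]tetradecyl}buta-1,3-dien-1-one (vinylketene, not isolated) | C#COc1c(OC)cc(CCCCCCCCCCCCCCC(=C)C=C=O)cc1OC | intermediate
14 | macrocyclic [2+2] adduct: cyclobut-2-en-1-one with the aryloxy group at C3 and the alk-1-en-2-yl group at C4, the two linked through ring B and the C14 chain (racemic, not isolated) | O=C1C=C2Oc3c(OC)cc(cc3OC)CCCCCCCCCCCCCCC(=C)C12 | intermediate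
15 | macrocyclic dienylketene: 3-aryloxy-5-alkylhexa-1,3,5-trien-1-one with the ketene and vinyl ends cis on the central double bond (not isolated) | O=C=C/C1=C\C(=C)CCCCCCCCCCCCCCc2cc(OC)c(O1)c(OC)c2 | intermediate
16 | macrocyclic 3-aryloxy-5-alkylcyclohexa-2,4-dien-1-one (keto tautomer of 17, not isolated) | O=C1C=C2C=C(C1)CCCCCCCCCCCCCCc1cc(OC)c(O2)c(OC)c1 | intermediate
17 | ring-B di-O-methyl ether of robustol: 22-membered macrocycle, ring A 5-hydroxy-1,3-phenylene, ring B 2,6-dimethoxy-1,4-phenylene on the ether oxygen, (CH2)14 bridge | Oc1cc2cc(c1)CCCCCCCCCCCCCCc1cc(OC)c(O2)c(OC)c1 | intermediate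
18 | robustol | Oc1cc2cc(c1)Oc1c(O)cc(cc1O)CCCCCCCCCCCCCC2 | target

Total step count: 6. Longest linear sequence: 6 steps (1 → 3 → 6 → 9 → 12 → 17 → 18).

Steps most likely to fail

1. Step 5 (proposed new method). The end-to-end ketene–alkyne cycloaddition may be too slow at the dilution it needs, so that thermal degradation of the ynol ether or bimolecular ketene–alkyne reaction to oligomers takes over. The fallback is a known intramolecular Ullmann diaryl ether macrocyclisation, here with an electron-rich para-alkyl phenol. It sets out from 1 and 4. Compound 1 would be protected (MOMCl, i-Pr2NEt) as 5-bromo-1,3-dimethoxy-2-(methoxymethoxy)benzene F1, converted with Mg/LiCl into [3,5-dimethoxy-4-(methoxymethoxy)phenyl]magnesium bromide F2 and coupled with excess 4 (Li2CuCl4) to 5-(14-bromotetradecyl)-1,3-dimethoxy-2-(methoxymethoxy)benzene F3. Bromine–magnesium exchange on commercial 1-(benzyloxy)-3,5-dibromobenzene (i-PrMgCl·LiCl) would give [3-(benzyloxy)-5-bromophenyl]magnesium chloride F4, whose copper-catalysed coupling with F3 would give 1-(benzyloxy)-3-bromo-5-{14-[3,5-dimethoxy-4-(methoxymethoxy)phenyl]tetradecyl}benzene F5. HCl in MeOH would free 4-{14-[3-(benzyloxy)-5-bromophenyl]tetradecyl}-2,6-dimethoxyphenol F6, and CuI/N,N-dimethylglycine/Cs2CO3 in dioxane at 2 mM and 100 °C would close the ring to the O-benzyl ether of 17 F7. Hydrogenolysis (H2, Pd/C, EtOAc) would come back to the route at 17.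

2. Step 4. The lithium cyclobutenoxide may undergo oxyanion-accelerated electrocyclic ring opening while the acetylide is being formed, or the ynol ether may be hydrated during the acidic unmasking. The fallback sets out from 9 and removes the alkoxide from the sequence. Silylation with N-(trimethylsilyl)imidazole would give the trimethylsilyl ether of 9 F8, n-BuLi (2.3 equiv, THF, −78 °C) would give the lithium aryloxyacetylide of that silyl ether F9, and a methanol quench would give the trimethylsilyl ether of 11 F10, which can be purified on base-washed silica. Brief exposure to AcOH–H2O–THF at 0 °C would then release ethanol and trimethylsilanol and come back to the route at 12.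

3. Step 2. Electron transfer from magnesium to the C–Cl bonds, or metalation of the vinylic C–H by the organomagnesium species, may erode the masked alkyne; the same concern applies to the Grignard formation of step 3. The fallback sets out from 1 and 4 and introduces the dichlorovinyl ether only after both organomagnesium steps. Silylation (TBSCl, imidazole) would give (4-bromo-2,6-dimethoxyphenoxy)(tert-butyl)dimethylsilane F11. Magnesium insertion would give {4-[(tert-butyldimethylsilyl)oxy]-3,5-dimethoxyphenyl}magnesium bromide F12, and copper-catalysed coupling with excess 4 would give [4-(14-bromotetradecyl)-2,6-dimethoxyphenoxy](tert-butyl)dimethylsilane F13. Magnesium insertion would give (14-{4-[(tert-butyldimethylsilyl)oxy]-3,5-dimethoxyphenyl}tetradecyl)magnesium bromide F14, and addition to 7 at −78 °C would give 1-(14-{4-[(tert-butyldimethylsilyl)oxy]-3,5-dimethoxyphenyl}tetradecyl)-3-ethoxycyclobut-2-en-1-ol F15. TBAF would free 3-ethoxy-1-[14-(4-hydroxy-3,5-dimethoxyphenyl)tetradecyl]cyclobut-2-en-1-ol F16, and dichlorovinylation with 2 (Cs2CO3, DMF, 40 °C) would come back to the route at 9.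

Further compounds

F1 | step 5 | 5-bromo-1,3-dimethoxy-2-(methoxymethoxy)benzene | COCOc1c(OC)cc(Br)cc1OC
F2 | step 5 | [3,5-dimethoxy-4-(methoxymethoxy)phenyl]magnesium bromide | COCOc1c(OC)cc([Mg]Br)cc1OC
F3 | step 5 | 5-(14-bromotetradecyl)-1,3-dimethoxy-2-(methoxymethoxy)benzene | COCOc1c(OC)cc(CCCCCCCCCCCCCCBr)cc1OC
F4 | step 5 | [3-(benzyloxy)-5-bromophenyl]magnesium chloride | Cl[Mg]c1cc(Br)cc(OCc2ccccc2)c1
F5 | step 5 | 1-(benzyloxy)-3-bromo-5-{14-[3,5-dimethoxy-4-(methoxymethoxy)phenyl]tetradecyl}benzene | COCOc1c(OC)cc(CCCCCCCCCCCCCCc2cc(Br)cc(OCc3ccccc3)c2)cc1OC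
F6 | step 5 | 4-{14-[3-(benzyloxy)-5-bromophenyl]tetradecyl}-2,6-dimethoxyphenol | COc1cc(CCCCCCCCCCCCCCc2cc(Br)cc(OCc3ccccc3)c2)cc(OC)c1O
F7 | step 5 | O-benzyl ether of 17 (benzyloxy on ring A, two methoxy groups on ring B) | C(c1ccccc1)Oc1cc2cc(c1)CCCCCCCCCCCCCCc1cc(OC)c(O2)c(OC)c1
F8 | step 4 | trimethylsilyl ether of 9 (racemic) | COc1cc(CCCCCCCCCCCCCCC2(O[Si](C)(C)C)CC(OCC)=C2)cc(OC)c1O/C(Cl)=C\Cl
F9 | step 4 | lithium aryloxyacetylide of the trimethylsilyl ether (racemic) | [Li]C#COc1c(OC)cc(CCCCCCCCCCCCCCC2(O[Si](C)(C)C)CC(OCC)=C2)cc1OC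
F10 | step 4 | trimethylsilyl ether of 11 (racemic) | C#COc1c(OC)cc(CCCCCCCCCCCCCCC2(O[Si](C)(C)C)CC(OCC)=C2)cc1OC
F11 | step 2 | (4-bromo-2,6-dimethoxyphenoxy)(tert-butyl)dimethylsilane | COc1cc(Br)cc(OC)c1O[Si](C)(C)C(C)(C)C
F12 | step 2 | {4-[(tert-butyldimethylsilyl)oxy]-3,5-dimethoxyphenyl}magnesium bromide | COc1cc([Mg]Br)cc(OC)c1O[Si](C)(C)C(C)(C)C
F13 | step 2 | [4-(14-bromotetradecyl)-2,6-dimethoxyphenoxy](tert-butyl)dimethylsilane | COc1cc(CCCCCCCCCCCCCCBr)cc(OC)c1O[Si](C)(C)C(C)(C)C
F14 | step 2 | (14-{4-[(tert-butyldimethylsilyl)oxy]-3,5-dimethoxyphenyl}tetradecyl)magnesium bromide | COc1cc(CCCCCCCCCCCCCC[Mg]Br)cc(OC)c1O[Si](C)(C)C(C)(C)C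
F15 | step 2 | 1-(14-{4-[(tert-butyldimethylsilyl)oxy]-3,5-dimethoxyphenyl}tetradecyl)-3-ethoxycyclobut-2-en-1-ol (racemic) | COc1cc(CCCCCCCCCCCCCCC2(O)CC(OCC)=C2)cc(OC)c1O[Si](C)(C)C(C)(C)C
F16 | step 2 | 3-ethoxy-1-[14-(4-hydroxy-3,5-dimethoxyphenyl)tetradecyl]cyclobut-2-en-1-ol (racemic) | COc1cc(CCCCCCCCCCCCCCC2(O)CC(OCC)=C2)cc(OC)c1O
A1 | direct plan | 4-(3-formyl-5-methoxyphenoxy)-3,5-dimethoxybenzaldehyde | COc1cc(C=O)cc(c1)Oc1c(OC)cc(C=O)cc1OC
A2 | direct plan | 1-{4-[3-(1-hydroxyoct-7-enyl)-5-methoxyphenoxy]-3,5-dimethoxyphenyl}oct-7-en-1-ol (diastereomer mixture) | COc1cc(C(O)CCCCCC=C)cc(c1)Oc1c(OC)cc(cc1OC)C(O)CCCCCC=C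
A3 | direct plan | macrocyclic alkene diol, 22-membered ring with hydroxyl groups at both benzylic bridge carbons and a C7=C8 double bond (E/Z and diastereomer mixture) | COc1cc2cc(c1)Oc1c(OC)cc(cc1OC)C(O)CCCCCC=CCCCCCC2O
A4 | direct plan | tri-O-methylrobustol | COc1cc2cc(c1)Oc1c(OC)cc(cc1OC)CCCCCCCCCCCCCC2
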